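**Plan**

1. Numbering used here: chain C1–C13 runs from the ethyl CH3 (C1) to the CH2 on the ring (C13); C3 carries CH2OH, C4 and C6 carry OH, C7 and C10 carry CH3. Ring: C14 (quaternary, CH3), C15 (ethyl), C16 (C=O), C17=C18, C19 (C(CH3)OH).
2. Retrosynthesis: the C16 carbonyl goes back to an allylic CH2 and the hydroxyls to silyl ethers and an acetonide. The C6–C7 bond is then cut into fragment A (C1–C6, a primary C6 benzoate) and fragment B (C7–C19, a secondary C7 boronic ester). Fragment B is cut further at C7–CH3, at C12–C13 and, in the ring, at C14–C19 and C15–C16; fragment A is cut at C3–C4.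
3. Forward: the cyclohexene ring arises first by a [4+2] cycloaddition. The C7–C12 chain (from citronellyl bromide) is joined at C13, the C19 carbinol is built, and C7 is converted to the boronic ester. Fragments A and B are then joined at C6–C7, C16 is oxidised and all protecting groups are removed.
4. Stereochemistry: C14/C15 come from the E-geometry of the enal and a chiral oxazaborolidinium catalyst; C19 from methyl addition anti to the cis CH3/ethyl pair; C10 from (S)-citronellyl bromide; C7 and C6 from (+)-sparteine; C3/C4 from an Evans auxiliary.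
5. Enabling feature: the C6 carbinol carbon (H, OH) is bonded directly to the CH3-bearing methine C7, and its other neighbour C5 carries no oxygen. C6 can therefore be an α-acyloxy carbanion derived from a primary alcohol ester, and its OH can be the oxidised C–B bond left after C7 migrates from boron to C6.

Key step: step 19

Remark: the cycloaddition of step 5 is expected to favour the endo adduct (silyloxy cis to formyl). Its silyloxy epimer, if formed, converges later because that carbon becomes a carbonyl.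

Abbreviations: TIB = 2,4,6-triisopropylbenzoyl; Bpin = 4,4,5,5-tetramethyl-1,3,2-dioxaborolan-2-yl; TIPS = triisopropylsilyl; TES = triethylsilyl; TBS = tert-butyldimethylsilyl.

**Chain piece (C7–C12)**

Step 1
Reactants: 1 (S)-citronellyl bromide [(S)-8-bromo-2,6-dimethyloct-2-ene]
Product: 2 (S)-6-bromo-4-methylhexan-1-ol
Conditions: O3, CH2Cl2/MeOH, −78 °C; NaBH4, −78 → 0 °C
Reagents that add atoms: ozone, [O-][O+]=O
Why: Ozonolysis with reductive work-up cleaves only the trisubstituted alkene and leaves the primary alcohol that becomes C7, while the chiral-pool methyl stereocentre (future C10) is untouched.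

Step 2
Reactants: 2 (S)-6-bromo-4-methylhexan-1-ol
Product: 3 (S)-6-bromo-4-methylhexyl 2,4,6-triisopropylbenzoate
Conditions: 2,4,6-triisopropylbenzoic acid, PPh3, DIAD, THF, 0 °C → rt
Reagents that add atoms: 2,4,6-triisopropylbenzoic acid, CC(C)c1cc(C(C)C)c(C(=O)O)c(C(C)C)c1
Why: Mitsunobu esterification of the unhindered primary alcohol installs the hindered benzoate that later serves as directing and leaving group at C7 and that resists organolithium attack.

Step 3
Reactants: 3 (S)-6-bromo-4-methylhexyl 2,4,6-triisopropylbenzoate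
Product: 4 (S)-6-iodo-4-methylhexyl 2,4,6-triisopropylbenzoate
Conditions: NaI, acetone, reflux
Reagents that add atoms: sodium iodide, [Na+].[I-]
Why: Finkelstein halide exchange on the primary bromide gives the iodide needed for clean iodine–lithium exchange.

**Ring and fragment B (C7–C19)**

Step 4
Reactants: 5 (E)-but-2-enal (crotonaldehyde)
Product: 6 (E)-1-(triisopropylsilyloxy)buta-1,3-diene
Conditions: TIPSOTf, Et3N, Et2O, 0 °C → rt
Reagents that add atoms: triisopropylsilyl triflate, CC(C)[Si](OS(=O)(=O)C(F)(F)F)(C(C)C)C(C)C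
Why: Soft enolisation and O-silylation of the vinylogous enolate (silyl dienol ether formation) should give the E-configured 1-silyloxydiene, whose bulky silyl group resists transfer to Lewis acids.

Step 5
Reactants: 6 (E)-1-(triisopropylsilyloxy)buta-1,3-diene; 7 (E)-2-methylpent-2-enal
Product: 8 (1R,2S,6S)-6-ethyl-1-methyl-2-(triisopropylsilyloxy)cyclohex-3-ene-1-carbaldehyde
Conditions: (R)-o-tolyl-CBS oxazaborolidine (20 mol%), Tf2NH (18 mol%), CH2Cl2, −78 → −40 °C
Reagents that add atoms: none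
Why: In this oxazaborolidinium-catalysed enantioselective Diels–Alder reaction the 1-silyloxy donor directs ortho regiochemistry and suprafacial addition to the E-enal places the C14 methyl and C15 ethyl cis; the boron-bound s-trans enal, stacked on the proximal phenyl of the (R)-catalyst, should leave open the Si face of the α-carbon (formyl > β-carbon > CH3), which sets C14 and C15.

Step 6
Reactants: 8 (1R,2S,6S)-6-ethyl-1-methyl-2-(triisopropylsilyloxy)cyclohex-3-ene-1-carbaldehyde
Product: 9 (E)-tosylhydrazone of aldehyde 8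
Conditions: TsNHNH2, THF, 4 Å molecular sieves, rt
Reagents that add atoms: 4-methylbenzenesulfonohydrazide, Cc1ccc(cc1)S(=O)(=O)NN
Why: Condensation of the non-enolisable aldehyde with tosylhydrazide gives the hydrazone that activates C13 for reductive alkylation.

Step 7
Reactants: 9 (E)-tosylhydrazone of aldehyde 8; 4 (S)-6-iodo-4-methylhexyl 2,4,6-triisopropylbenzoate
Product: 13 (R)-7-[(1R,2S,6S)-6-ethyl-1-methyl-2-(triisopropylsilyloxy)cyclohex-3-en-1-yl]-4-methylheptyl 2,4,6-triisopropylbenzoate, via N-silyl tosylhydrazone 10 (not isolated), via alkyllithium 11 (not isolated), via monoalkyl diazene 12 (not isolated)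
Conditions: 9: TBSOTf, Et3N, THF, −78 °C; 4: t-BuLi (2 equiv), Et2O/pentane, −78 °C; combine at −78 °C; AcOH, CF3CH2OH, −78 °C → rt
Reagents that add atoms: none
Why: Reductive alkylation of an N-silyl tosylhydrazone: the alkyllithium from iodine–lithium exchange adds to the C=N carbon, and acid-induced loss of the silyl group, sulfinate and N2 from the monoalkyl diazene leaves the C12–C13 bond at the methylene level with no alkene to reduce; the hindered benzoate is inert to alkyllithiums at −78 °C.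

Step 8
Reactants: 13 (R)-7-[(1R,2S,6S)-6-ethyl-1-methyl-2-(triisopropylsilyloxy)cyclohex-3-en-1-yl]-4-methylheptyl 2,4,6-triisopropylbenzoate
Product: 14 (R)-7-[(1R,2S,6S)-6-ethyl-2-hydroxy-1-methylcyclohex-3-en-1-yl]-4-methylheptyl 2,4,6-triisopropylbenzoate
Conditions: TBAF, THF, rt → 50 °C
Reagents that add atoms: none
Why: Fluoride desilylation frees the allylic alcohol at C19, and the hindered benzoate is stable to fluoride.

Step 9
Reactants: 14 (R)-7-[(1R,2S,6S)-6-ethyl-2-hydroxy-1-methylcyclohex-3-en-1-yl]-4-methylheptyl 2,4,6-triisopropylbenzoate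
Product: 15 (R)-7-[(1R,6S)-6-ethyl-1-methyl-2-oxocyclohex-3-en-1-yl]-4-methylheptyl 2,4,6-triisopropylbenzoate
Conditions: Dess–Martin periodinane, CH2Cl2, 0 °C → rt
Reagents that add atoms: none
Why: Dess–Martin oxidation of the secondary allylic alcohol gives the enone with C19 as carbonyl and removes the stereocentre formed unselectively in step 5.

Step 10
Reactants: 15 (R)-7-[(1R,6S)-6-ethyl-1-methyl-2-oxocyclohex-3-en-1-yl]-4-methylheptyl 2,4,6-triisopropylbenzoate
Product: 16 (R)-7-[(1R,2R,6S)-6-ethyl-2-hydroxy-1,2-dimethylcyclohex-3-en-1-yl]-4-methylheptyl 2,4,6-triisopropylbenzoate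
Conditions: MeLi, CeCl3, THF, −78 °C
Reagents that add atoms: methyllithium, [Li]C
Why: Organocerium 1,2-addition to the hindered enone (α′-carbon quaternary, so only γ-deprotonation could compete, and the weakly basic cerium reagent suppresses it); in either half-chair the ring face carrying the cis C14 methyl and C15 ethyl holds an axial group, so methyl should enter anti to both and set C19 with OH cis to the C14 methyl.

Step 11
Reactants: 16 (R)-7-[(1R,2R,6S)-6-ethyl-2-hydroxy-1,2-dimethylcyclohex-3-en-1-yl]-4-methylheptyl 2,4,6-triisopropylbenzoate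
Product: 17 (R)-7-[(1R,2R,6S)-6-ethyl-1,2-dimethyl-2-(triethylsilyloxy)cyclohex-3-en-1-yl]-4-methylheptyl 2,4,6-triisopropylbenzoate
Conditions: TESOTf, 2,6-lutidine, CH2Cl2, −78 → 0 °C
Reagents that add atoms: triethylsilyl triflate, CC[Si](CC)(CC)OS(=O)(=O)C(F)(F)F
Why: Silylation with the reactive triflate masks the tertiary allylic alcohol, which would otherwise quench the carbanions of steps 12 and 19.

Step 12
Reactants: 17 (R)-7-[(1R,2R,6S)-6-ethyl-1,2-dimethyl-2-(triethylsilyloxy)cyclohex-3-en-1-yl]-4-methylheptyl 2,4,6-triisopropylbenzoate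
Product: 20 2-{(2R,5R)-8-[(1R,2R,6S)-6-ethyl-1,2-dimethyl-2-(triethylsilyloxy)cyclohex-3-en-1-yl]-5-methyloctan-2-yl}-4,4,5,5-tetramethyl-1,3,2-dioxaborolane, via α-lithio benzoate 18 (not isolated), via boronate complex 19 (not isolated)
Conditions: sBuLi, (+)-sparteine, Et2O, −78 °C; MeBpin, −78 °C → 40 °C
Reagents that add atoms: 2,4,4,5,5-pentamethyl-1,3,2-dioxaborolane (MeBpin), CB1OC(C)(C)C(C)(C)O1
Why: Lithiation–borylation homologation: (+)-sparteine-directed deprotonation gives the configurationally stable (R)-α-lithio benzoate, MeBpin is captured with retention, and anti-periplanar 1,2-shift of methyl with loss of the benzoate (inversion) should set the C7 boronic ester as R.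

**Fragment A (C1–C6)**

Step 13
Reactants: 21 but-3-en-1-ol
Product: 22 but-3-en-1-yl 2,4,6-triisopropylbenzoate
Conditions: 2,4,6-triisopropylbenzoic acid, PPh3, DIAD, THF, 0 °C → rt
Reagents that add atoms: 2,4,6-triisopropylbenzoic acid, CC(C)c1cc(C(C)C)c(C(=O)O)c(C(C)C)c1
Why: Mitsunobu esterification places the hindered benzoate on the oxygen that will stay on C6.

Step 14
Reactants: 22 but-3-en-1-yl 2,4,6-triisopropylbenzoate
Product: 23 3-oxopropyl 2,4,6-triisopropylbenzoate
Conditions: OsO4 (2 mol%), NaIO4, 2,6-lutidine, dioxane/H2O, rt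
Reagents that add atoms: osmium tetroxide, O=[Os](=O)(=O)=O; sodium periodate (terminal oxidant), [Na+].[O-]I(=O)(=O)=O
Why: Lemieux–Johnson oxidative cleavage of the terminal alkene gives the C4 aldehyde without touching the electron-rich, hindered arene.

Step 15
Reactants: 24 (S)-4-benzyloxazolidin-2-one; 25 butanoyl chloride
Product: 26 (S)-4-benzyl-3-butanoyloxazolidin-2-one
Conditions: n-BuLi, THF, −78 °C; 25, −78 → 0 °C
Reagents that add atoms: none
Why: N-acylation of the lithiated oxazolidinone gives the imide for the aldol reaction.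

Step 16
Reactants: 26 (S)-4-benzyl-3-butanoyloxazolidin-2-one; 23 3-oxopropyl 2,4,6-triisopropylbenzoate
Product: 28 (S)-4-benzyl-3-[(2S,3R)-2-ethyl-3-hydroxy-5-(2,4,6-triisopropylbenzoyloxy)pentanoyl]oxazolidin-2-one, via boron enolate 27 (not isolated)
Conditions: Bu2BOTf, Et3N, CH2Cl2, 0 °C; 23, −78 → 0 °C; H2O2, MeOH, pH 7 buffer
Reagents that add atoms: none
Why: Evans syn-aldol reaction: the Z-boron enolate reacts through a chair transition state on the face opposite the benzyl group, which sets C3 and C4 (2S,3R in the adduct, both R in the target once the carbonyl is CH2OH).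

Step 17
Reactants: 28 (S)-4-benzyl-3-[(2S,3R)-2-ethyl-3-hydroxy-5-(2,4,6-triisopropylbenzoyloxy)pentanoyl]oxazolidin-2-one
Product: 29 (3R,4R)-3-hydroxy-4-(hydroxymethyl)hexyl 2,4,6-triisopropylbenzoate
Conditions: LiBH4, MeOH (1 equiv), THF, 0 °C
Reagents that add atoms: none
Why: Reductive removal of the auxiliary converts the imide carbonyl to the C3 hydroxymethyl group, and the hindered benzoate is not reduced.

Step 18
Reactants: 29 (3R,4R)-3-hydroxy-4-(hydroxymethyl)hexyl 2,4,6-triisopropylbenzoate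
Product: 30 2-[(4R,5R)-5-ethyl-2,2-dimethyl-1,3-dioxan-4-yl]ethyl 2,4,6-triisopropylbenzoate
Conditions: 2,2-dimethoxypropane, PPTS (cat.), CH2Cl2, rt
Reagents that add atoms: 2,2-dimethoxypropane, COC(C)(C)OC
Why: Acetonide formation ties the 1,3-diol into a 1,3-dioxane that is stable to sBuLi and to basic peroxide.

**Fragment union and end game**

Step 19
Reactants: 30 2-[(4R,5R)-5-ethyl-2,2-dimethyl-1,3-dioxan-4-yl]ethyl 2,4,6-triisopropylbenzoate; 20 2-{(2R,5R)-8-[(1R,2R,6S)-6-ethyl-1,2-dimethyl-2-(triethylsilyloxy)cyclohex-3-en-1-yl]-5-methyloctan-2-yl}-4,4,5,5-tetramethyl-1,3,2-dioxaborolane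
Product: 34 (2S,3R,6R)-1-[(4R,5R)-5-ethyl-2,2-dimethyl-1,3-dioxan-4-yl]-9-[(1R,2R,6S)-6-ethyl-1,2-dimethyl-2-(triethylsilyloxy)cyclohex-3-en-1-yl]-3,6-dimethylnonan-2-ol, via α-lithio benzoate 31 (not isolated), via boronate complex 32 (not isolated), via C6 boronic ester 33 (not isolated)
Conditions: 30 (1.4 equiv), sBuLi, (+)-sparteine, Et2O, −78 °C; 20, −78 °C, then 40 °C; NaOH (2 M), H2O2 (30%), THF, 0 °C → rt
Reagents that add atoms: hydrogen peroxide, OO
Why: (+)-Sparteine-complexed sBuLi removes one diastereotopic α-proton of the primary benzoate 30 to give the configurationally stable carbenoid 31, boronic ester 20 adds to it with retention to form the ate complex 32, and on warming the C7 alkyl group migrates from boron to C6 anti-periplanar to the departing triisopropylbenzoate (inversion at C6, retention at C7), after which basic peroxide replaces boron by hydroxyl with retention. The closest known reaction type is the lithiation–borylation homologation of secondary pinacol boronic esters with sparteine-lithiated primary 2,4,6-triisopropylbenzoates. No ring is closed. The C6 stereocentre (S) is set by the chiral diamine (reagent control, intended to override the dioxane stereocentres), whereas C7 (R) is carried over unchanged from 20, so the 6,7-anti and 4,6-syn relationships follow from the use of (+)-sparteine in steps 12 and 19. The step needs deprotonation only at the O–CH2 group and carbon rather than oxygen migration in 32; the hindered benzoate (stable to sBuLi, good leaving group) and the absence of carbonyl or free hydroxyl groups in 20 (C16 still CH2, C19–OH silylated) should secure both.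

Step 20
Reactants: 34 (2S,3R,6R)-1-[(4R,5R)-5-ethyl-2,2-dimethyl-1,3-dioxan-4-yl]-9-[(1R,2R,6S)-6-ethyl-1,2-dimethyl-2-(triethylsilyloxy)cyclohex-3-en-1-yl]-3,6-dimethylnonan-2-ol
Product: 35 triethylsilyl ether of alcohol 34 at the C6 oxygen
Conditions: TESOTf, 2,6-lutidine, CH2Cl2, −78 °C
Reagents that add atoms: triethylsilyl triflate, CC[Si](CC)(CC)OS(=O)(=O)C(F)(F)F
Why: Silylation protects the only free (secondary) alcohol from the oxidant of step 21.

Step 21
Reactants: 35 triethylsilyl ether of alcohol 34 at the C6 oxygen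
Product: 36 the C16 ketone of 35 [ring: (1R,2R,6R)-6-ethyl-1,2-dimethyl-5-oxo-2-(triethylsilyloxy)cyclohex-3-en-1-yl]
Conditions: Rh2(cap)4 (cap = caprolactamate, 1 mol%), TBHP (70% aq.), K2CO3 (cat.), CH2Cl2, rt
Reagents that add atoms: tert-butyl hydroperoxide, CC(C)(C)OO
Why: Dirhodium-catalysed allylic C–H oxidation by tert-butylperoxy radicals: C16 is the only allylic carbon bearing hydrogen (C19 is fully substituted), and trapping of the allyl radical at C16 rather than at the neopentyl-like C18 should give the enone directly.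

Step 22
Reactants: 36 the C16 ketone of 35
Product: 37 (4R,5R,6R)-5-[(4R,7R,8S,10R,11R)-8,10-dihydroxy-11-(hydroxymethyl)-4,7-dimethyltridecyl]-6-ethyl-4-hydroxy-4,5-dimethylcyclohex-2-en-1-one (CNP0104178.2)
Conditions: HF (48% aq.), MeCN, 0 °C → rt
Reagents that add atoms: none
Why: Global acidic deprotection removes both triethylsilyl ethers and the acetonide in one operation; the γ-hydroxy enone resists ionisation because the carbonyl destabilises the allyl cation, and the mild conditions should spare the C15 stereocentre.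

**Compound list**

1 | (S)-citronellyl bromide, (S)-8-bromo-2,6-dimethyloct-2-ene | CC(C)=CCC[C@H](C)CCBr | starting material
2 | (S)-6-bromo-4-methylhexan-1-ol | OCCC[C@H](C)CCBr | intermediate
3 | (S)-6-bromo-4-methylhexyl 2,4,6-triisopropylbenzoate | CC(C)c1cc(C(C)C)c(C(=O)OCCC[C@H](C)CCBr)c(C(C)C)c1 | intermediate
4 | (S)-6-iodo-4-methylhexyl 2,4,6-triisopropylbenzoate | CC(C)c1cc(C(C)C)c(C(=O)OCCC[C@H](C)CCI)c(C(C)C)c1 | intermediate
5 | (E)-but-2-enal (crotonaldehyde) | C/C=C/C=O | starting material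
6 | (E)-1-(triisopropylsilyloxy)buta-1,3-diene | C=C/C=C/O[Si](C(C)C)(C(C)C)C(C)C | intermediate
7 | (E)-2-methylpent-2-enal | CC/C=C(\C)C=O | starting material
8 | (1R,2S,6S)-6-ethyl-1-methyl-2-(triisopropylsilyloxy)cyclohex-3-ene-1-carbaldehyde | O=C[C@]1(C)[C@@H](CC)CC=C[C@@H]1O[Si](C(C)C)(C(C)C)C(C)C | intermediate
9 | (E)-tosylhydrazone of aldehyde 8 (ring stereocentres as in 8) | Cc1ccc(cc1)S(=O)(=O)N/N=C/[C@]1(C)[C@@H](CC)CC=C[C@@H]1O[Si](C(C)C)(C(C)C)C(C)C | intermediate
10 | N-(tert-butyldimethylsilyl) derivative of tosylhydrazone 9 (silyl on the sulfonamide nitrogen) | Cc1ccc(cc1)S(=O)(=O)N(/N=C/[C@]2(C)[C@@H](CC)CC=C[C@@H]2O[Si](C(C)C)(C(C)C)C(C)C)[Si](C)(C)C(C)(C)C | intermediate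
11 | alkyllithium from iodide 4 (lithium in place of iodine) | CC(C)c1cc(C(C)C)c(C(=O)OCCC[C@H](C)CC[Li])c(C(C)C)c1 | intermediate
12 | monoalkyl diazene: 13 carrying N=NH on C13 (C13 epimers) | N=NC(CC[C@@H](C)CCCOC(=O)c1c(C(C)C)cc(C(C)C)cc1C(C)C)[C@]2(C)[C@@H](CC)CC=C[C@@H]2O[Si](C(C)C)(C(C)C)C(C)C | intermediate
13 | (R)-7-[(1R,2S,6S)-6-ethyl-1-methyl-2-(triisopropylsilyloxy)cyclohex-3-en-1-yl]-4-methylheptyl 2,4,6-triisopropylbenzoate | CC(C)c1cc(C(C)C)c(C(=O)OCCC[C@H](C)CCC[C@]2(C)[C@@H](CC)CC=C[C@@H]2O[Si](C(C)C)(C(C)C)C(C)C)c(C(C)C)c1 | intermediate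
14 | (R)-7-[(1R,2S,6S)-6-ethyl-2-hydroxy-1-methylcyclohex-3-en-1-yl]-4-methylheptyl 2,4,6-triisopropylbenzoate | CC(C)c1cc(C(C)C)c(C(=O)OCCC[C@H](C)CCC[C@]2(C)[C@@H](CC)CC=C[C@@H]2O)c(C(C)C)c1 | intermediate
15 | (R)-7-[(1R,6S)-6-ethyl-1-methyl-2-oxocyclohex-3-en-1-yl]-4-methylheptyl 2,4,6-triisopropylbenzoate | CC(C)c1cc(C(C)C)c(C(=O)OCCC[C@H](C)CCC[C@]2(C)[C@@H](CC)CC=CC2=O)c(C(C)C)c1 | intermediate
16 | (R)-7-[(1R,2R,6S)-6-ethyl-2-hydroxy-1,2-dimethylcyclohex-3-en-1-yl]-4-methylheptyl 2,4,6-triisopropylbenzoate | CC(C)c1cc(C(C)C)c(C(=O)OCCC[C@H](C)CCC[C@]2(C)[C@@H](CC)CC=C[C@@]2(C)O)c(C(C)C)c1 | intermediate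
17 | (R)-7-[(1R,2R,6S)-6-ethyl-1,2-dimethyl-2-(triethylsilyloxy)cyclohex-3-en-1-yl]-4-methylheptyl 2,4,6-triisopropylbenzoate | CC(C)c1cc(C(C)C)c(C(=O)OCCC[C@H](C)CCC[C@]2(C)[C@@H](CC)CC=C[C@@]2(C)O[Si](CC)(CC)CC)c(C(C)C)c1 | intermediate
18 | (R)-α-lithio derivative of benzoate 17 (lithium on C7) | CC(C)c1cc(C(C)C)c(C(=O)O[C@H]([Li])CC[C@H](C)CCC[C@]2(C)[C@@H](CC)CC=C[C@@]2(C)O[Si](CC)(CC)CC)c(C(C)C)c1 | intermediate
19 | lithium boronate complex of 18 with MeBpin (boron bonded to C7, methyl and pinacolate) | [Li+].C[B-]1(OC(C)(C)C(C)(C)O1)[C@@H](OC(=O)c1c(C(C)C)cc(C(C)C)cc1C(C)C)CC[C@H](C)CCC[C@]2(C)[C@@H](CC)CC=C[C@@]2(C)O[Si](CC)(CC)CC | intermediate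
20 | 2-{(2R,5R)-8-[(1R,2R,6S)-6-ethyl-1,2-dimethyl-2-(triethylsilyloxy)cyclohex-3-en-1-yl]-5-methyloctan-2-yl}-4,4,5,5-tetramethyl-1,3,2-dioxaborolane (fragment B) | CC1(C)OB(OC1(C)C)[C@H](C)CC[C@H](C)CCC[C@]2(C)[C@@H](CC)CC=C[C@@]2(C)O[Si](CC)(CC)CC | intermediate
21 | but-3-en-1-ol | C=CCCO | starting material
22 | but-3-en-1-yl 2,4,6-triisopropylbenzoate | C=CCCOC(=O)c1c(C(C)C)cc(C(C)C)cc1C(C)C | intermediate
23 | 3-oxopropyl 2,4,6-triisopropylbenzoate | O=CCCOC(=O)c1c(C(C)C)cc(C(C)C)cc1C(C)C | intermediate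
24 | (S)-4-benzyloxazolidin-2-one | O=C1N[C@@H](Cc2ccccc2)CO1 | starting material
25 | butanoyl chloride | CCCC(Cl)=O | starting material
26 | (S)-4-benzyl-3-butanoyloxazolidin-2-one | CCCC(=O)N1C(=O)OC[C@@H]1Cc1ccccc1 | intermediate
27 | (Z)-dibutylboron enolate of imide 26 | CC/C=C(\OB(CCCC)CCCC)N1C(=O)OC[C@@H]1Cc1ccccc1 | intermediate
28 | (S)-4-benzyl-3-[(2S,3R)-2-ethyl-3-hydroxy-5-(2,4,6-triisopropylbenzoyloxy)pentanoyl]oxazolidin-2-one | CC[C@H](C(=O)N1C(=O)OC[C@@H]1Cc1ccccc1)[C@H](O)CCOC(=O)c1c(C(C)C)cc(C(C)C)cc1C(C)C | intermediate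
29 | (3R,4R)-3-hydroxy-4-(hydroxymethyl)hexyl 2,4,6-triisopropylbenzoate | CC[C@H](CO)[C@H](O)CCOC(=O)c1c(C(C)C)cc(C(C)C)cc1C(C)C | intermediate
30 | 2-[(4R,5R)-5-ethyl-2,2-dimethyl-1,3-dioxan-4-yl]ethyl 2,4,6-triisopropylbenzoate (fragment A) | CC[C@@H]1COC(C)(C)O[C@@H]1CCOC(=O)c1c(C(C)C)cc(C(C)C)cc1C(C)C | intermediate
31 | (R)-α-lithio derivative of benzoate 30 (lithium on C6) | CC[C@@H]1COC(C)(C)O[C@@H]1C[C@@H]([Li])OC(=O)c1c(C(C)C)cc(C(C)C)cc1C(C)C | intermediate
32 | lithium boronate complex of 31 with 20 (boron bonded to C6, C7 and pinacolate) | [Li+].CC[C@@H]1COC(C)(C)O[C@@H]1C[C@H](OC(=O)c1c(C(C)C)cc(C(C)C)cc1C(C)C)[B-]1(OC(C)(C)C(C)(C)O1)[C@H](C)CC[C@H](C)CCC[C@]2(C)[C@@H](CC)CC=C[C@@]2(C)O[Si](CC)(CC)CC | intermediate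
33 | C6 pinacol boronic ester: 34 with Bpin in place of the C6 hydroxyl (C6 S) | CC[C@@H]1COC(C)(C)O[C@@H]1C[C@H](B1OC(C)(C)C(C)(C)O1)[C@H](C)CC[C@H](C)CCC[C@]2(C)[C@@H](CC)CC=C[C@@]2(C)O[Si](CC)(CC)CC | intermediate
34 | (2S,3R,6R)-1-[(4R,5R)-5-ethyl-2,2-dimethyl-1,3-dioxan-4-yl]-9-[(1R,2R,6S)-6-ethyl-1,2-dimethyl-2-(triethylsilyloxy)cyclohex-3-en-1-yl]-3,6-dimethylnonan-2-ol | CC[C@@H]1COC(C)(C)O[C@@H]1C[C@H](O)[C@H](C)CC[C@H](C)CCC[C@]2(C)[C@@H](CC)CC=C[C@@]2(C)O[Si](CC)(CC)CC | intermediate
35 | triethylsilyl ether of alcohol 34 at the C6 oxygen | CC[C@@H]1COC(C)(C)O[C@@H]1C[C@H](O[Si](CC)(CC)CC)[C@H](C)CC[C@H](C)CCC[C@]2(C)[C@@H](CC)CC=C[C@@]2(C)O[Si](CC)(CC)CC | intermediate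
36 | C16 ketone of 35, ring (1R,2R,6R)-6-ethyl-1,2-dimethyl-5-oxo-2-(triethylsilyloxy)cyclohex-3-en-1-yl | CC[C@@H]1COC(C)(C)O[C@@H]1C[C@H](O[Si](CC)(CC)CC)[C@H](C)CC[C@H](C)CCC[C@]2(C)[C@@H](CC)C(=O)C=C[C@@]2(C)O[Si](CC)(CC)CC | intermediate
37 | (4R,5R,6R)-5-[(4R,7R,8S,10R,11R)-8,10-dihydroxy-11-(hydroxymethyl)-4,7-dimethyltridecyl]-6-ethyl-4-hydroxy-4,5-dimethylcyclohex-2-en-1-one | CC[C@H](CO)[C@H](O)C[C@H](O)[C@H](C)CC[C@H](C)CCC[C@]1(C)[C@@H](CC)C(=O)C=C[C@@]1(C)O | target

**Step count and risks**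

Total step count: 22. Longest linear sequence: 13 steps (steps 4–12 and 19–22 from crotonaldehyde; equally steps 1–3, 7–12 and 19–22 from citronellyl bromide).

Steps most likely to fail:

1. Step 19. Proton removal at C6 may be incomplete or of the wrong sense if (+)-sparteine is mismatched with the dioxane stereocentres. Capture of the diamine-bound carbenoid by the hindered secondary boronic ester and the following 1,2-shift may also be slow, which allows oxygen migration or carbenoid decomposition. Fallback: setting out from 30, deprotonation with sBuLi/(+)-sparteine (Et2O, −78 °C) and quenching with Me3SnCl should give, with retention, the (R)-α-trimethylstannyl benzoate F1, from which the minor diastereomer is removed by chromatography. Tin–lithium exchange (n-BuLi, Et2O, −78 °C) then regenerates the diamine-free carbenoid 31, which is more reactive towards hindered boronic esters. Addition of 20, warming and oxidative work-up as in step 19 return to the route at 34.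

2. Step 7. Addition of the alkyllithium to the neopentyl-type C=N carbon may be sluggish, so that deprotonation or decomposition of the silyl hydrazone competes. Fallback: setting out from 8, alkyllithium 11 (from 4 as in step 7) is added to the aldehyde itself (THF, −78 °C) to give the secondary alcohol F2 as a mixture of C13 epimers. This is converted to the S-methyl xanthate F3 (NaH, CS2, MeI, THF) and deoxygenated under Barton–McCombie conditions (Bu3SnH, AIBN, toluene, 80 °C), which returns to the route at 13.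

3. Step 21. The peroxy radical may be trapped at the other end of the allyl radical (C18, giving the transposed enone), and C–H bonds next to oxygen may be over-oxidised. Fallback: setting out from 35, SeO2 (cat.)/TBHP in CH2Cl2 is used; the ene reaction at C18 followed by a [2,3]-shift can place oxygen only on C16, giving the allylic alcohol F4 (C16 epimers). Dess–Martin periodinane then oxidises F4 to the enone, which returns to the route at 36.

Further compounds
F1 | step 19 | (R)-2-[(4R,5R)-5-ethyl-2,2-dimethyl-1,3-dioxan-4-yl]-1-(trimethylstannyl)ethyl 2,4,6-triisopropylbenzoate | CC[C@@H]1COC(C)(C)O[C@@H]1C[C@@H]([Sn](C)(C)C)OC(=O)c1c(C(C)C)cc(C(C)C)cc1C(C)C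
F2 | step 7 | (4S)-7-[(1S,2S,6S)-6-ethyl-1-methyl-2-(triisopropylsilyloxy)cyclohex-3-en-1-yl]-7-hydroxy-4-methylheptyl 2,4,6-triisopropylbenzoate (both C13 epimers) | CC(C)c1cc(C(C)C)c(C(=O)OCCC[C@H](C)CCC(O)[C@]2(C)[C@@H](CC)CC=C[C@@H]2O[Si](C(C)C)(C(C)C)C(C)C)c(C(C)C)c1
F3 | step 7 | S-methyl xanthate of alcohol F2 (O-alkyl S-methyl dithiocarbonate at C13) | CC(C)c1cc(C(C)C)c(C(=O)OCCC[C@H](C)CCC(OC(=S)SC)[C@]2(C)[C@@H](CC)CC=C[C@@H]2O[Si](C(C)C)(C(C)C)C(C)C)c(C(C)C)c1
F4 | step 21 | C16 allylic alcohol of 35 (hydroxyl on C16, both epimers) | CC[C@@H]1COC(C)(C)O[C@@H]1C[C@H](O[Si](CC)(CC)CC)[C@H](C)CC[C@H](C)CCC[C@]2(C)[C@@H](CC)C(O)C=C[C@@]2(C)O[Si](CC)(CC)CC
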